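The plan opens the trans-fused α-methylene-γ-lactone (ring B: C7, C8, O, C12, C11) and the cyclohexene (ring A: C5–C10) at once, at their shared bond C7–C8 and at C11–C12. C8 (aldehyde) and C7 (β-carbon of a vinylphosphonate) are both acceptor carbons. SmI2 reverses the polarity of C8, the ketyl closes ring A, and carbonyldiimidazole (C12) then bridges the C8 alkoxide and the C11 phosphonate carbanion, closing ring B. The open radical transition state should give the trans fusion that a metal-templated allene/aldehyde/CO union would not. The C6 carbinol alone relays C7 and C8. The precursor is an acyclic aldehyde with a stereodefined tetrasubstituted alkene, made from (S)-citronellic acid.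

Key step: step 12

Remark: seco-eudesmane numbering is used throughout. Ring A = C5, C6, C7, C8, C9, C10. Ring B = C7, C8, O, C12, C11. C13 is the exocyclic CH2, C14 is the CH2O on C10, and the side chain C4(CH3)–C3–C2–C1–O sits on C5. (S)-Citronellic acid is taken as commercial (otherwise one Pinnick oxidation from (S)-citronellal).

Step 1
Reactants: 1 (S)-citronellic acid, (3S)-3,7-dimethyloct-6-enoic acid
Product: 2 Weinreb amide (3S)-N-methoxy-N,3,7-trimethyloct-6-enamide
Conditions: MeNHOMe·HCl, EDC·HCl, N-methylmorpholine, CH2Cl2, 0 °C → rt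
Reagents that add atoms: N,O-dimethylhydroxylamine hydrochloride, CNOC.Cl
Why: Carbodiimide amide coupling gives the Weinreb amide (C6) that later stops acetylide addition at the ketone stage, and the C4 centre from the chiral pool is untouched.

Step 2
Reactants: 2 Weinreb amide; 3 (tert-butyldimethylsilyloxy)acetaldehyde
Product: 4 aldol adduct (3S)-2-[2-(tert-butyldimethylsilyloxy)-1-hydroxyethyl]-N-methoxy-N,3,7-trimethyloct-6-enamide (C5 and C10 epimers)
Conditions: LDA, THF, −78 °C; then 3, −78 °C; aq. NH4Cl
Reagents that add atoms: none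
Why: The aldol addition of the lithium amide enolate joins C5 to C10, and both new centres are erased in steps 3 and 4, so no control is needed.

Step 3
Reactants: 4 aldol adduct
Product: 5 β-keto amide (3S)-2-[(tert-butyldimethylsilyloxy)acetyl]-N-methoxy-N,3,7-trimethyloct-6-enamide (C5 epimers)
Conditions: Dess–Martin periodinane, CH2Cl2, 0 °C → rt
Reagents that add atoms: none
Why: Dess–Martin oxidation of the secondary alcohol spares the silyl ether and the trisubstituted alkene and gives the 1,3-dicarbonyl needed for a chelated enolate.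

Step 4
Reactants: 5 β-keto amide
Product: 6 (Z)-enol triflate (C5=C10; OTf on C10 cis to the amide carbonyl C6, CH2OTBS cis to C4)
Conditions: NaH, THF, 0 °C; then Comins' reagent, 0 °C → rt
Reagents that add atoms: Comins' reagent, N-(5-chloro-2-pyridyl)bis(trifluoromethanesulfonimide), O=S(=O)(N(c1ccc(Cl)cn1)S(=O)(=O)C(F)(F)F)C(F)(F)F
Why: O-triflation of the sodium-chelated enolate, whose enolate oxygen is held cis to the amide carbonyl, should fix the (Z)-enol triflate and with it the later cis relation of C6 and C9.

Step 5
Reactants: 6 (Z)-enol triflate; 7 (1,3-dioxolan-2-ylmethyl)zinc bromide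
Product: 8 (E)-tetrasubstituted enamide (C10 carries CH2(1,3-dioxolan-2-yl) cis to the amide carbonyl and CH2OTBS cis to C4)
Conditions: PdCl2(dppf) (cat.), THF, 50 °C
Reagents that add atoms: none
Why: Negishi coupling of an electron-poor alkenyl triflate proceeds with retention of alkene geometry and brings in C9 and C8, with C8 already masked at the aldehyde level.

Step 6
Reactants: 8 (E)-enamide
Product: 10 C1 primary alcohol of the (E)-enamide, via C1 aldehyde 9 (not isolated)
Conditions: O3, CH2Cl2/MeOH, Sudan Red 7B, −78 °C; then NaBH4, −78 → 0 °C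
Reagents that add atoms: ozone, [O-][O+]=O
Why: Indicator-controlled ozonolysis is selective for the electron-rich trisubstituted alkene over the hindered, carbonyl-bearing tetrasubstituted one, and the borohydride work-up gives the C1 alcohol without touching the Weinreb amide.

Step 7
Reactants: 10 C1 alcohol; 11 ethynylmagnesium bromide
Product: 12 ethynyl ketone (C6 ketone flanked by the ethynyl group C7≡C11 and the tetrasubstituted alkene, free C1 hydroxyl)
Conditions: 11 (excess), THF, 0 °C → rt; aq. NH4Cl
Reagents that add atoms: none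
Why: In this Weinreb ketone synthesis the first equivalent only deprotonates the C1 hydroxyl, and the chelated tetrahedral adduct prevents over-addition.

Step 8
Reactants: 12 ethynyl ketone
Product: 13 (6S)-propargylic alcohol (diol with free C1 and C6 hydroxyls)
Conditions: (R)-2-methyl-CBS-oxazaborolidine (cat.), catecholborane, toluene, −78 °C; then MeOH, aq. NaHCO3
Reagents that add atoms: none
Why: In the Corey–Bakshi–Shibata reduction the small ethynyl and the large tetrasubstituted alkenyl group are well differentiated, so the (R)-catalyst should set (6S) by catalyst control, and catecholborane at low temperature spares the alkyne.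

Step 9
Reactants: 13 diol
Product: 14 C1 acetate with free (6S)-propargylic hydroxyl
Conditions: AcCl, 2,4,6-collidine, CH2Cl2, −78 °C
Reagents that add atoms: acetyl chloride, CC(=O)Cl
Why: Selective acylation with acetyl chloride and collidine at low temperature takes the unhindered primary alcohol and leaves the hindered secondary carbinol free.

Step 10
Reactants: 14 C1 acetate; 15 4,4,5,5-tetramethyl-1,3,2-dioxaphospholane 2-oxide (pinacol H-phosphonate)
Product: 16 (E)-alkenylphosphonate (C7H=C11H–P(O)(pinacolato), free (6S)-hydroxyl)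
Conditions: RhBr(PPh3)3 (cat.), acetone, rt
Reagents that add atoms: none
Why: Rhodium-catalysed hydrophosphorylation of a terminal alkyne is a syn, anti-Markovnikov addition of the P–H bond that gives the (E)-alkenylphosphonate and tolerates the free hydroxyl.

Step 11
Reactants: 16 (E)-alkenylphosphonate
Product: 18 C8 aldehyde bearing the (6S)-OTES group plus the (E)-alkenylphosphonate, via lutidinium mixed acetal 17 (not isolated)
Conditions: TESOTf, 2,6-lutidine, CH2Cl2, 0 °C; then H2O
Reagents that add atoms: triethylsilyl trifluoromethanesulfonate, CC[Si](CC)(CC)OS(=O)(=O)C(F)(F)F; water, O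
Why: The silyl triflate/lutidine acetal cleavage silylates O6 and turns the aldehyde-derived dioxolane into a lutidinium mixed acetal that water cleaves under nearly neutral conditions, which should keep the β,γ-unsaturated aldehyde out of conjugation.

Step 12
Reactants: 18 C8 aldehyde; 19 1,1'-carbonyldiimidazole
Product: 22 trans-fused α-phosphono-γ-lactone (H6/H7 cis; H7/H8 trans; C11 epimers), via diiodosamarium alkoxide carbanion 20 (not isolated), via imidazolyl carbonate carbanion 21 (not isolated)
Conditions: SmI2, HMPA, THF, −78 °C, slow addition of 18, no proton source; then 19, −78 → 0 °C; aq. NH4Cl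
Reagents that add atoms: none
Why: Proposed new method: divalent samarium reduces the C8 aldehyde to a ketyl radical that adds 6-exo-trig to C7 of the (E)-vinylphosphonate (closing ring A and joining two acceptor carbons), a second electron turns the α-phosphonyl radical into the C11 carbanion, and carbonyldiimidazole then acylates the C8 alkoxide so that the carbanion attacks the imidazolyl carbonate 5-exo-trig (closing ring B and forming C11–C12). The closest known reaction type is the SmI2 ketyl–olefin cyclisation onto enoates or vinyl sulfones followed by trapping of the organosamarium with an external electrophile, whereas a vinylphosphonate acceptor and a one-carbon bis-electrophile that bridges alkoxide and carbanion go beyond it. C7 is controlled by C6: allylic 1,2-strain with the C5 side chain holds the OTES group pseudoaxial in the half-chair, and the phosphonovinyl arm then sits pseudoequatorial, cis to O6. C8 is controlled by the bulky HMPA-solvated samarium ketyl oxygen, which takes the pseudoequatorial site anti to the acceptor, so O8 and C11 end up trans-diequatorial, while C11 is a mixture that step 13 erases. The step needs cyclisation to outrun pinacol coupling, simple reduction and proton transfer, which the cis-alkene tether, the electron-poor acceptor, slow addition of 18 to excess reductant and the absence of any OH group should secure.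

Step 13
Reactants: 22 α-phosphono lactone; 23 formaldehyde
Product: 24 bis-silylated α-methylene-γ-lactone (O6-TES, O14-TBS, C1 acetate)
Conditions: aq. 23, K2CO3, THF, 0 °C → rt
Reagents that add atoms: none
Why: Horner–Wadsworth–Emmons olefination of the α-phosphono lactone with formaldehyde under mild carbonate conditions installs C13, removes the C11 stereocentre and tolerates the acetate.

Step 14
Reactants: 24 bis-silyl ether
Product: 25 diol (free C6 and C14 hydroxyls)
Conditions: HF·pyridine, pyridine, THF, 0 °C → rt
Reagents that add atoms: none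
Why: Buffered fluoride desilylation cleaves both silyl ethers without conjugate addition to the α-methylene lactone and leaves the acetate and the lactone intact.

Step 15
Reactants: 25 diol; 26 methacrylic anhydride
Product: 27 target CNP0122587.1, [(3aR,4S,7aR)-5-[(2S)-5-acetoxypentan-2-yl]-4-hydroxy-3-methylene-2-oxo-2,3,3a,4,7,7a-hexahydrobenzofuran-6-yl]methyl methacrylate
Conditions: 26, Et3N, DMAP (cat.), CH2Cl2, −20 °C
Reagents that add atoms: none
Why: DMAP-catalysed acylation discriminates the primary allylic C14 hydroxyl from the hindered, pseudoaxial secondary C6 hydroxyl.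

Compound list
1 | (S)-citronellic acid | C[C@@H](CCC=C(C)C)CC(=O)O | starting material
2 | (3S)-N-methoxy-N,3,7-trimethyloct-6-enamide | C[C@@H](CCC=C(C)C)CC(=O)N(C)OC | intermediate
3 | (tert-butyldimethylsilyloxy)acetaldehyde | O=CCO[Si](C)(C)C(C)(C)C | starting material
4 | aldol adduct (C5 and C10 epimers) | C[C@@H](CCC=C(C)C)C(C(O)CO[Si](C)(C)C(C)(C)C)C(=O)N(C)OC | intermediate
5 | β-keto amide (C5 epimers) | C[C@@H](CCC=C(C)C)C(C(=O)CO[Si](C)(C)C(C)(C)C)C(=O)N(C)OC | intermediate
6 | (Z)-enol triflate | CON(C)C(=O)/C([C@@H](C)CCC=C(C)C)=C(\OS(=O)(=O)C(F)(F)F)CO[Si](C)(C)C(C)(C)C | intermediate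
7 | (1,3-dioxolan-2-ylmethyl)zinc bromide | Br[Zn]CC1OCCO1 | starting material
8 | (E)-tetrasubstituted enamide with dioxolane | CON(C)C(=O)/C([C@@H](C)CCC=C(C)C)=C(\CC1OCCO1)CO[Si](C)(C)C(C)(C)C | intermediate
9 | C1 aldehyde (not isolated) | CON(C)C(=O)/C([C@@H](C)CCC=O)=C(\CC1OCCO1)CO[Si](C)(C)C(C)(C)C | intermediate
10 | C1 alcohol | CON(C)C(=O)/C([C@@H](C)CCCO)=C(\CC1OCCO1)CO[Si](C)(C)C(C)(C)C | intermediate
11 | ethynylmagnesium bromide | C#C[Mg]Br | starting material
12 | ethynyl ketone | C#CC(=O)/C([C@@H](C)CCCO)=C(\CC1OCCO1)CO[Si](C)(C)C(C)(C)C | intermediate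
13 | (6S)-propargylic alcohol, diol | C#C[C@H](O)/C([C@@H](C)CCCO)=C(\CC1OCCO1)CO[Si](C)(C)C(C)(C)C | intermediate
14 | C1 acetate | C#C[C@H](O)/C([C@@H](C)CCCOC(C)=O)=C(\CC1OCCO1)CO[Si](C)(C)C(C)(C)C | intermediate
15 | 4,4,5,5-tetramethyl-1,3,2-dioxaphospholane 2-oxide | O=[PH]1OC(C)(C)C(C)(C)O1 | starting material
16 | (E)-alkenylphosphonate | CC1(C)OP(=O)(/C=C/[C@H](O)/C([C@@H](C)CCCOC(C)=O)=C(\CC2OCCO2)CO[Si](C)(C)C(C)(C)C)OC1(C)C | intermediate
17 | lutidinium mixed acetal triflate (not isolated) | CC1(C)OP(=O)(/C=C/[C@H](O[Si](CC)(CC)CC)/C([C@@H](C)CCCOC(C)=O)=C(\CC(OCCO[Si](CC)(CC)CC)[n+]2c(C)cccc2C)CO[Si](C)(C)C(C)(C)C)OC1(C)C.[O-]S(=O)(=O)C(F)(F)F | intermediate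
18 | C8 aldehyde, precursor of the key step | CC1(C)OP(=O)(/C=C/[C@H](O[Si](CC)(CC)CC)/C([C@@H](C)CCCOC(C)=O)=C(\CC=O)CO[Si](C)(C)C(C)(C)C)OC1(C)C | intermediate
19 | 1,1'-carbonyldiimidazole | O=C(n1ccnc1)n1ccnc1 | starting material
20 | diiodosamarium alkoxide carbanion (not isolated) | CC(C)(C)[Si](C)(C)OCC1=C([C@@H](C)CCCOC(C)=O)[C@@H](O[Si](CC)(CC)CC)[C@@H]([CH-]P2(=O)OC(C)(C)C(C)(C)O2)[C@H]([O-])C1.[Sm+3].[Sm+3].[I-].[I-].[I-].[I-] | intermediate
21 | imidazolyl carbonate carbanion (not isolated) | CC(C)(C)[Si](C)(C)OCC1=C([C@@H](C)CCCOC(C)=O)[C@@H](O[Si](CC)(CC)CC)[C@@H]([CH-]P2(=O)OC(C)(C)C(C)(C)O2)[C@H](OC(=O)n2ccnc2)C1.[Sm+3].[I-].[I-] | intermediate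
22 | trans-fused α-phosphono-γ-lactone (C11 epimers) | CC(C)(C)[Si](C)(C)OCC1=C([C@@H](C)CCCOC(C)=O)[C@@H](O[Si](CC)(CC)CC)[C@H]2C(P3(=O)OC(C)(C)C(C)(C)O3)C(=O)O[C@@H]2C1 | intermediate
23 | formaldehyde | C=O | starting material
24 | bis-silylated α-methylene-γ-lactone | CC(C)(C)[Si](C)(C)OCC1=C([C@@H](C)CCCOC(C)=O)[C@@H](O[Si](CC)(CC)CC)[C@H]2C(=C)C(=O)O[C@@H]2C1 | intermediate
25 | C6,C14-diol | OCC1=C([C@@H](C)CCCOC(C)=O)[C@@H](O)[C@H]2C(=C)C(=O)O[C@@H]2C1 | intermediate
26 | methacrylic anhydride | C=C(C)C(=O)OC(=O)C(C)=C | starting material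
27 | CNP0122587.1 | C=C(C)C(=O)OCC1=C([C@@H](C)CCCOC(C)=O)[C@@H](O)[C@H]2C(=C)C(=O)O[C@@H]2C1 | target

Total step count: 15. Longest linear sequence: 15 steps (from 1).

Steps most likely to fail

Step 12 (the proposed new method). The C11 carbanion may be protonated early by the enolisable aldehyde. Pinacol dimerisation or plain reduction of the aldehyde may compete, and facial selectivity at C7 and C8 may be poor. The alkoxide may attack phosphorus, or both nucleophilic sites may be acylated separately.
- The fallback buys the C11–C12 bond, uses only known chemistry, sets out from 14 and comes back at 24.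
- Semihydrogenation of 14 (Pd/CaCO3 poisoned with Pb(OAc)2, quinoline, H2) would give the allylic alcohol F1.
- Cross-metathesis with methyl acrylate (second-generation Hoveyda–Grubbs catalyst) would give the (E)-γ-hydroxy enoate F2.
- TESOTf/2,6-lutidine and then water would give the aldehyde F3.
- The well-established SmI2/MeOH ketyl–enoate 6-exo cyclisation would give the trans-hydroxy ester F4.
- PPTS in warm benzene would close the saturated trans-lactone F5.
- One equivalent of LiHMDS and Eschenmoser's salt would give the Mannich base F6. The lactone is more acidic than the acetate.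
- MeI and then NaHCO3 would lead to 24.

Step 7. Addition to the hindered, twisted amide may be slow, and base-induced loss of formaldehyde from the N-methoxy group may compete.
- The fallback replaces ketone formation and reduction by an asymmetric C–C bond formation. It sets out from 10 and comes back at 13, so it also bypasses step 8.
- DIBAL-H at −78 °C would give the tetrasubstituted enal F7.
- Me2Zn, trimethylsilylacetylene and the ProPhenol ligand enantiomer that delivers the (R)-carbinol would give the silylated propargylic alcohol F8.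
- K2CO3 in MeOH would give 13.

Step 5. Oxidative addition and transmetalation at the fully substituted alkenyl triflate may be slow. The organozinc reagent may lose β-alkoxide, and the alkene geometry may erode.
- The fallback brings in C9 and C8 as a slim sp unit. It sets out from 6 and comes back at 8.
- Sonogashira coupling with trimethylsilylacetylene (PdCl2(PPh3)2, CuI, Et3N) would give the silylated enyne F9.
- K2CO3 in MeOH would give the terminal enyne F10.
- Dicyclohexylborane and then NaBO3 (anti-Markovnikov hydration, selective for the terminal alkyne) would give the aldehyde F11.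
- Ethylene glycol with PPTS would give 8.

Further compounds
F1 | step 12 | (6S)-allylic alcohol | C=C[C@H](O)/C([C@@H](C)CCCOC(C)=O)=C(\CC1OCCO1)CO[Si](C)(C)C(C)(C)C
F2 | step 12 | (E)-γ-hydroxy enoate | COC(=O)/C=C/[C@H](O)/C([C@@H](C)CCCOC(C)=O)=C(\CC1OCCO1)CO[Si](C)(C)C(C)(C)C
F3 | step 12 | O6-TES enoate aldehyde | COC(=O)/C=C/[C@H](O[Si](CC)(CC)CC)/C([C@@H](C)CCCOC(C)=O)=C(\CC=O)CO[Si](C)(C)C(C)(C)C
F4 | step 12 | trans-hydroxy ester | CC(C)(C)[Si](C)(C)OCC1=C([C@@H](C)CCCOC(C)=O)[C@@H](O[Si](CC)(CC)CC)[C@@H](CC(=O)OC)[C@H](O)C1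
F5 | step 12 | saturated trans-fused lactone | CC(C)(C)[Si](C)(C)OCC1=C([C@@H](C)CCCOC(C)=O)[C@@H](O[Si](CC)(CC)CC)[C@H]2CC(=O)O[C@@H]2C1
F6 | step 12 | α-(dimethylaminomethyl) lactone | CC(C)(C)[Si](C)(C)OCC1=C([C@@H](C)CCCOC(C)=O)[C@@H](O[Si](CC)(CC)CC)[C@H]2C(CN(C)C)C(=O)O[C@@H]2C1
F7 | step 7 | tetrasubstituted enal | O=C/C([C@@H](C)CCCO)=C(\CC1OCCO1)CO[Si](C)(C)C(C)(C)C
F8 | step 7 | (6R)-trimethylsilyl propargylic alcohol | C[Si](C)(C)C#C[C@H](O)/C([C@@H](C)CCCO)=C(\CC1OCCO1)CO[Si](C)(C)C(C)(C)C
F9 | step 5 | silylated enyne | CON(C)C(=O)/C([C@@H](C)CCC=C(C)C)=C(\C#C[Si](C)(C)C)CO[Si](C)(C)C(C)(C)C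
F10 | step 5 | terminal enyne | CON(C)C(=O)/C([C@@H](C)CCC=C(C)C)=C(\C#C)CO[Si](C)(C)C(C)(C)C
F11 | step 5 | C8 aldehyde of the enamide | CON(C)C(=O)/C([C@@H](C)CCC=C(C)C)=C(\CC=O)CO[Si](C)(C)C(C)(C)C
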